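**Retrosynthetic overview**
1. The target is opened at its ketone to a benzyl β-keto ester, ArA–CH(CO2Bn)–CO–CH2–ArB, with both phenols as benzyl ethers; one neutral hydrogenolysis/decarboxylation releases the target.
2. The key C–C bond (ArA–CH to C=O) comes from a crossed Claisen condensation: lithium enolate of a mixed homophthalate diester (ArA) plus the acyl imidazole of the ArB-acetic acid.
3. The ArB acid comes from 2-allyl-4-chloro-3,5-dimethoxyphenol (aromatic Claisen rearrangement on the symmetric 4-chloro-3,5-dimethoxyphenol), itself from 1,3-dimethoxybenzene by ortho-lithiation/chlorination and Ir borylation/oxidation.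
4. The ArA homophthalate comes from methyl 2-allyl-3-(benzyloxy)-5-methylbenzoate (Stille allylation of a salicylate triflate), itself from methyl 5-methylsalicylate by Duff formylation, Dakin oxidation and selective 3-O-benzylation.
5. No ring is formed; both benzene rings are bought and only substituted.

Assumption: the target SMILES has no stereocentre, so the compound is achiral and needs no stereocontrol; stereocentres in intermediates are racemic and are destroyed later.

**Fragment B (ArB-acetic acid)**

Step 1
Reactants: 1 1,3-dimethoxybenzene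
Product: 2 2-chloro-1,3-dimethoxybenzene
Conditions: n-BuLi (1.1 equiv), THF, 0 °C → rt, 2 h; then C2Cl6 (1.15 equiv), −78 °C → rt
Reagents that add atoms: hexachloroethane ClC(Cl)(Cl)C(Cl)(Cl)Cl
Why: Directed ortho-metalation removes the C2–H between the two methoxy groups (the most acidic), and the aryllithium is chlorinated by Cl+ transfer from hexachloroethane.

Step 2
Reactants: 2 2-chloro-1,3-dimethoxybenzene
Product: 4 4-chloro-3,5-dimethoxyphenol, via arylboronate 3 (not isolated)
Conditions: [Ir(OMe)(cod)]2 (1.5 mol %), dtbpy (3 mol %), B2pin2 (1.0 equiv), THF, 80 °C; evaporate; Oxone (1.1 equiv), acetone–H2O 1:1, rt, 15 min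
Reagents that add atoms: bis(pinacolato)diboron CC1(C)OB(OC1(C)C)B1OC(C)(C)C(C)(C)O1 (boryl group of 3); potassium peroxymonosulfate (Oxone) [K+].[O-]S(=O)(=O)OO (phenol oxygen of 4)
Why: Sterically controlled Ir-catalysed C–H borylation takes the only C–H not ortho to a substituent (C5, para to Cl), and oxidation of the C–B bond gives the symmetric phenol.

Step 3
Reactants: 4 4-chloro-3,5-dimethoxyphenol
Product: 5 5-(allyloxy)-2-chloro-1,3-dimethoxybenzene
Conditions: allyl bromide (1.3 equiv), K2CO3 (2 equiv), acetone, reflux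
Reagents that add atoms: allyl bromide C=CCBr
Why: Williamson ether synthesis on an unhindered phenoxide with a reactive allylic halide.

Step 4
Reactants: 5 5-(allyloxy)-2-chloro-1,3-dimethoxybenzene
Product: 6 2-allyl-4-chloro-3,5-dimethoxyphenol
Conditions: N,N-diethylaniline, 195 °C, sealed tube, N2, 6 h
Reagents that add atoms: none
Why: Aromatic Claisen rearrangement; the two ortho positions are equivalent and the para position is blocked by Cl, so only one regioisomer can form.

Step 5
Reactants: 6 2-allyl-4-chloro-3,5-dimethoxyphenol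
Product: 7 2-allyl-1-(benzyloxy)-4-chloro-3,5-dimethoxybenzene
Conditions: BnBr (1.2 equiv), K2CO3 (2 equiv), DMF, 50 °C
Reagents that add atoms: benzyl bromide BrCc1ccccc1
Why: Williamson benzylation gives a phenol protecting group that survives oxidation and strong base and is removed under neutral conditions at the end.

Step 6
Reactants: 7 2-allyl-1-(benzyloxy)-4-chloro-3,5-dimethoxybenzene
Product: 9 2-[6-(benzyloxy)-3-chloro-2,4-dimethoxyphenyl]acetaldehyde, via diol 8 (not isolated)
Conditions: OsO4 (2 mol %), NaIO4 (4 equiv), 2,6-lutidine (2 equiv), dioxane–H2O 3:1, rt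
Reagents that add atoms: osmium tetroxide O=[Os](=O)(=O)=O (catalytic, delivers the oxygen); sodium periodate [Na+].[O-]I(=O)(=O)=O (terminal oxygen source)
Why: Lemieux–Johnson oxidation (dihydroxylation to racemic diol 8, then periodate glycol cleavage) cuts only the terminal alkene and spares the very electron-rich arene and benzyl ether that ozone could attack.

Step 7
Reactants: 9 2-[6-(benzyloxy)-3-chloro-2,4-dimethoxyphenyl]acetaldehyde
Product: 10 2-[6-(benzyloxy)-3-chloro-2,4-dimethoxyphenyl]acetic acid
Conditions: NaClO2 (3 equiv), NaH2PO4 (3 equiv), 2-methyl-2-butene (10 equiv), t-BuOH–H2O 4:1, 0 °C → rt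
Reagents that add atoms: sodium chlorite [Na+].[O-]Cl=O
Why: Pinnick oxidation converts the aldehyde to the acid under buffered conditions while 2-methyl-2-butene traps HOCl before it can chlorinate the electron-rich ring.

**Fragment A (mixed homophthalate diester)**

Step 8
Reactants: 11 methyl 2-hydroxy-5-methylbenzoate
Product: 12 methyl 3-formyl-2-hydroxy-5-methylbenzoate
Conditions: hexamethylenetetramine (2 equiv), TFA, reflux, 12 h; then 2 M HCl, 60 °C
Reagents that add atoms: hexamethylenetetramine C1N2CN3CN1CN(C2)C3 (formyl carbon); water O (formyl oxygen)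
Why: Duff formylation is ortho-selective for phenols, and with the para position blocked by the methyl group only C3 can react.

Step 9
Reactants: 12 methyl 3-formyl-2-hydroxy-5-methylbenzoate
Product: 14 methyl 2,3-dihydroxy-5-methylbenzoate, via aryl formate 13 (not isolated)
Conditions: 30% H2O2 (1.2 equiv), 1 M NaOH (1.0 equiv), THF–H2O, 0 °C → rt, N2; then dilute HCl to pH 4
Reagents that add atoms: hydrogen peroxide OO
Why: Dakin oxidation of an ortho-hydroxybenzaldehyde (aryl migration driven by the phenoxide, then formate hydrolysis) installs the second oxygen, with exactly one equivalent of base so that the methyl ester is not saponified.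

Step 10
Reactants: 14 methyl 2,3-dihydroxy-5-methylbenzoate
Product: 15 methyl 3-(benzyloxy)-2-hydroxy-5-methylbenzoate
Conditions: NaH (2.2 equiv), DMSO, rt, 30 min, Ar; BnBr (1.0 equiv), rt; 1 M HCl work-up
Reagents that add atoms: benzyl bromide BrCc1ccccc1
Why: Regioselective Williamson alkylation of the catecholate dianion: the 3-oxide, neither conjugated with nor chelated to the ester, is the more nucleophilic oxygen and takes the single equivalent of benzyl bromide.

Step 11
Reactants: 15 methyl 3-(benzyloxy)-2-hydroxy-5-methylbenzoate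
Product: 16 methyl 3-(benzyloxy)-5-methyl-2-{[(trifluoromethyl)sulfonyl]oxy}benzoate
Conditions: Tf2O (1.3 equiv), pyridine (3 equiv), CH2Cl2, 0 °C → rt
Reagents that add atoms: trifluoromethanesulfonic anhydride O=S(=O)(OS(=O)(=O)C(F)(F)F)C(F)(F)F
Why: O-Sulfonylation of the salicylate phenol gives an aryl triflate activated for oxidative addition by the ortho ester.

Step 12
Reactants: 16 methyl 3-(benzyloxy)-5-methyl-2-{[(trifluoromethyl)sulfonyl]oxy}benzoate
Product: 17 methyl 2-allyl-3-(benzyloxy)-5-methylbenzoate
Conditions: allylSnBu3 (1.5 equiv), Pd(PPh3)4 (5 mol %), LiCl (3 equiv), DMF, 90 °C; KF work-up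
Reagents that add atoms: allyltributylstannane C=CC[Sn](CCCC)(CCCC)CCCC
Why: Stille cross-coupling of salicylate triflates with allylstannane (LiCl-promoted) is a robust way to place carbon between the ester and the ether oxygen.

Step 13
Reactants: 17 methyl 2-allyl-3-(benzyloxy)-5-methylbenzoate
Product: 19 methyl 3-(benzyloxy)-5-methyl-2-(2-oxoethyl)benzoate, via ozonide 18 (not isolated)
Conditions: O3, CH2Cl2, −78 °C (Sudan III end-point); PPh3 (1.5 equiv), −78 °C → rt
Reagents that add atoms: ozone [O-][O+]=O
Why: Ozonolysis with reductive work-up is used here because a diol intermediate could lactonise onto the ortho ester, while this ester-deactivated arene and the benzyl ether tolerate ozone at −78 °C.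

Step 14
Reactants: 19 methyl 3-(benzyloxy)-5-methyl-2-(2-oxoethyl)benzoate
Product: 20 2-[2-(benzyloxy)-6-(methoxycarbonyl)-4-methylphenyl]acetic acid
Conditions: NaClO2 (3 equiv), NaH2PO4 (3 equiv), 2-methyl-2-butene (10 equiv), t-BuOH–H2O 4:1, 0 °C → rt (crude 19 used at once)
Reagents that add atoms: sodium chlorite [Na+].[O-]Cl=O
Why: Pinnick oxidation is mild and fast enough to oxidise the cyclisation-prone homobenzylic aldehyde before it can close onto the ortho ester.

Step 15
Reactants: 20 2-[2-(benzyloxy)-6-(methoxycarbonyl)-4-methylphenyl]acetic acid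
Product: 21 methyl 3-(benzyloxy)-2-[2-(benzyloxy)-2-oxoethyl]-5-methylbenzoate
Conditions: BnBr (1.1 equiv), KHCO3 (1.5 equiv), DMF, rt
Reagents that add atoms: benzyl bromide BrCc1ccccc1
Why: Carboxylate O-alkylation with a weak base differentiates the two esters (aryl CO2Me kept, aliphatic CO2Bn removable by hydrogenolysis) without enolising the acidic benzylic CH2.

**Fragment union and end game**

Step 16
Reactants: 10 2-[6-(benzyloxy)-3-chloro-2,4-dimethoxyphenyl]acetic acid; 21 methyl 3-(benzyloxy)-2-[2-(benzyloxy)-2-oxoethyl]-5-methylbenzoate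
Product: 23 benzyl 2-[2-(benzyloxy)-6-(methoxycarbonyl)-4-methylphenyl]-4-[6-(benzyloxy)-3-chloro-2,4-dimethoxyphenyl]-3-oxobutanoate, via acyl imidazole 22 (not isolated)
Conditions: (a) 10 (1.3 equiv), CDI (1.25 equiv), THF, rt, 1 h; (b) 21 (1.0 equiv), LiHMDS (3.3 equiv), THF, −78 °C, 45 min; add (a) dropwise, −78 → −40 °C, 2 h; AcOH (4 equiv) at −78 °C
Reagents that add atoms: 1,1'-carbonyldiimidazole O=C(n1ccnc1)n1ccnc1 (imidazolyl group of 22 only)
Why: Crossed Claisen condensation in which the lithium enolate of the more acidic α-aryl ester 21 is C-acylated by acyl imidazole 22 (extra base absorbs the imidazole N–H and the acidic product); the new α-stereocentre forms as a racemate and is removed in step 17.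

Step 17
Reactants: 23 benzyl 2-[2-(benzyloxy)-6-(methoxycarbonyl)-4-methylphenyl]-4-[6-(benzyloxy)-3-chloro-2,4-dimethoxyphenyl]-3-oxobutanoate
Product: 25 methyl 2-[3-(3-chloro-6-hydroxy-2,4-dimethoxyphenyl)-2-oxopropyl]-3-hydroxy-5-methylbenzoate, via keto acid 24 (not isolated)
Conditions: H2 (1 atm), 5% Pd/C, EtOAc–AcOH 100:1, rt, stopped at full debenzylation (LC-MS); filter; filtrate 40 °C, 1 h
Reagents that add atoms: none
Why: Hydrogenolysis cleaves both aryl benzyl ethers and the benzyl ester under neutral conditions, and the α-aryl β-keto acid 24 then decarboxylates on gentle warming, erasing the racemic centre while the hindered, electron-rich Ar–Cl and the acid-sensitive keto phenol ester are spared.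

**Compound list**
1 | 1,3-dimethoxybenzene | COc1cccc(OC)c1 | starting material
2 | 2-chloro-1,3-dimethoxybenzene | COc1cccc(OC)c1Cl | intermediate
3 | 2-(4-chloro-3,5-dimethoxyphenyl)-4,4,5,5-tetramethyl-1,3,2-dioxaborolane | COc1cc(B2OC(C)(C)C(C)(C)O2)cc(OC)c1Cl | intermediate (not isolated)
4 | 4-chloro-3,5-dimethoxyphenol | COc1cc(O)cc(OC)c1Cl | intermediate
5 | 5-(allyloxy)-2-chloro-1,3-dimethoxybenzene | C=CCOc1cc(OC)c(Cl)c(OC)c1 | intermediate
6 | 2-allyl-4-chloro-3,5-dimethoxyphenol | C=CCc1c(O)cc(OC)c(Cl)c1OC | intermediate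
7 | 2-allyl-1-(benzyloxy)-4-chloro-3,5-dimethoxybenzene | C=CCc1c(OCc2ccccc2)cc(OC)c(Cl)c1OC | intermediate
8 | 3-[6-(benzyloxy)-3-chloro-2,4-dimethoxyphenyl]propane-1,2-diol (racemic) | OCC(O)Cc1c(OCc2ccccc2)cc(OC)c(Cl)c1OC | intermediate (not isolated)
9 | 2-[6-(benzyloxy)-3-chloro-2,4-dimethoxyphenyl]acetaldehyde | O=CCc1c(OCc2ccccc2)cc(OC)c(Cl)c1OC | intermediate
10 | 2-[6-(benzyloxy)-3-chloro-2,4-dimethoxyphenyl]acetic acid | OC(=O)Cc1c(OCc2ccccc2)cc(OC)c(Cl)c1OC | intermediate
11 | methyl 2-hydroxy-5-methylbenzoate | COC(=O)c1cc(C)ccc1O | starting material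
12 | methyl 3-formyl-2-hydroxy-5-methylbenzoate | COC(=O)c1cc(C)cc(C=O)c1O | intermediate
13 | methyl 3-(formyloxy)-2-hydroxy-5-methylbenzoate | COC(=O)c1cc(C)cc(OC=O)c1O | intermediate (not isolated)
14 | methyl 2,3-dihydroxy-5-methylbenzoate | COC(=O)c1cc(C)cc(O)c1O | intermediate
15 | methyl 3-(benzyloxy)-2-hydroxy-5-methylbenzoate | COC(=O)c1cc(C)cc(OCc2ccccc2)c1O | intermediate
16 | methyl 3-(benzyloxy)-5-methyl-2-{[(trifluoromethyl)sulfonyl]oxy}benzoate | COC(=O)c1cc(C)cc(OCc2ccccc2)c1OS(=O)(=O)C(F)(F)F | intermediate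
17 | methyl 2-allyl-3-(benzyloxy)-5-methylbenzoate | COC(=O)c1cc(C)cc(OCc2ccccc2)c1CC=C | intermediate
18 | methyl 3-(benzyloxy)-5-methyl-2-[(1,2,4-trioxolan-3-yl)methyl]benzoate (racemic) | COC(=O)c1cc(C)cc(OCc2ccccc2)c1CC1OCOO1 | intermediate (not isolated)
19 | methyl 3-(benzyloxy)-5-methyl-2-(2-oxoethyl)benzoate | COC(=O)c1cc(C)cc(OCc2ccccc2)c1CC=O | intermediate
20 | 2-[2-(benzyloxy)-6-(methoxycarbonyl)-4-methylphenyl]acetic acid | COC(=O)c1cc(C)cc(OCc2ccccc2)c1CC(=O)O | intermediate
21 | methyl 3-(benzyloxy)-2-[2-(benzyloxy)-2-oxoethyl]-5-methylbenzoate | COC(=O)c1cc(C)cc(OCc2ccccc2)c1CC(=O)OCc1ccccc1 | intermediate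
22 | 2-[6-(benzyloxy)-3-chloro-2,4-dimethoxyphenyl]-1-(1H-imidazol-1-yl)ethan-1-one | O=C(Cc1c(OCc2ccccc2)cc(OC)c(Cl)c1OC)n1ccnc1 | intermediate (not isolated)
23 | benzyl 2-[2-(benzyloxy)-6-(methoxycarbonyl)-4-methylphenyl]-4-[6-(benzyloxy)-3-chloro-2,4-dimethoxyphenyl]-3-oxobutanoate (racemic, keto/enol mixture) | COC(=O)c1cc(C)cc(OCc2ccccc2)c1C(C(=O)OCc1ccccc1)C(=O)Cc1c(OCc2ccccc2)cc(OC)c(Cl)c1OC | intermediate
24 | 4-(3-chloro-6-hydroxy-2,4-dimethoxyphenyl)-2-[2-hydroxy-6-(methoxycarbonyl)-4-methylphenyl]-3-oxobutanoic acid (racemic) | COC(=O)c1cc(C)cc(O)c1C(C(=O)O)C(=O)Cc1c(O)cc(OC)c(Cl)c1OC | intermediate (not isolated)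
25 | methyl 2-[3-(3-chloro-6-hydroxy-2,4-dimethoxyphenyl)-2-oxopropyl]-3-hydroxy-5-methylbenzoate (achiral) | COC(=O)c1cc(C)cc(O)c1CC(=O)Cc1c(O)cc(OC)c(Cl)c1OC | target

**Step count and risks**

Total step count: 17. Longest linear sequence: 10 steps (11 → 25, steps 8–17); the other branch (1 → 10, steps 1–7) joins at step 16.

Three steps most likely to fail:

Step 16 (crossed Claisen). The acyl imidazole 22 is enolisable (proton transfer or ketene formation), and the product enolate can close onto the ortho methyl ester to give an isocoumarin if the mixture warms. The fallback avoids the β-keto ester and the decarboxylation altogether and uses a laterally lithiated o-toluate as the nucleophile. It sets out from triflate 16 and acid 10 and comes back to the route at 25. Suzuki–Miyaura methylation of 16 (trimethylboroxine, Pd(PPh3)4, K2CO3, dioxane, 100 °C) gives methyl 3-(benzyloxy)-2,5-dimethylbenzoate F1. Acid 10 is converted (EDC·HCl, HOBt, MeNHOMe·HCl, i-Pr2NEt, CH2Cl2) into the Weinreb amide 2-[6-(benzyloxy)-3-chloro-2,4-dimethoxyphenyl]-N-methoxy-N-methylacetamide F2. LDA (THF, −78 °C) deprotonates the 2-methyl group of F1 (ortho to the ester), and the resulting dienolate is acylated by F2 to give the ketone methyl 3-(benzyloxy)-2-{3-[6-(benzyloxy)-3-chloro-2,4-dimethoxyphenyl]-2-oxopropyl}-5-methylbenzoate F3. Hydrogenolysis of F3 under the conditions of step 17 gives 25.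

Step 17 (global hydrogenolysis and decarboxylation). Hydrodechlorination of the aryl chloride can compete, and the free keto phenol ester can cyclise (benzofuran or isocoumarin) if acid or heat is overdone. The fallback replaces reductive cleavage by Lewis-acid debenzylation with a cation scavenger. It sets out from 23 and comes back at 25. BCl3 (6 equiv) and pentamethylbenzene (10 equiv) in CH2Cl2 at −78 °C, quenched cold with MeOH–CHCl3, remove all three benzyl groups without touching Ar–Cl; the resulting keto acid 24 decarboxylates on warming to rt. This fallback makes no compound outside the list (new compound: none F0).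

Step 10 (regioselective mono-benzylation). Some 2-O-benzyl or bis-benzyl product may form. The fallback replaces selective alkylation by exhaustive protection followed by chelation-controlled mono-deprotection. It sets out from 14 and comes back at 15. BnBr (2.5 equiv), K2CO3, DMF, 60 °C gives methyl 2,3-bis(benzyloxy)-5-methylbenzoate F4. BCl3 (1.1 equiv), CH2Cl2, −78 °C then cleaves only the benzyl ether ortho to the ester, which chelates boron through the carbonyl, to give 15.

**Further compounds**
F1 | step 16 | methyl 3-(benzyloxy)-2,5-dimethylbenzoate | COC(=O)c1cc(C)cc(OCc2ccccc2)c1C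
F2 | step 16 | 2-[6-(benzyloxy)-3-chloro-2,4-dimethoxyphenyl]-N-methoxy-N-methylacetamide | CON(C)C(=O)Cc1c(OCc2ccccc2)cc(OC)c(Cl)c1OC
F3 | step 16 | methyl 3-(benzyloxy)-2-{3-[6-(benzyloxy)-3-chloro-2,4-dimethoxyphenyl]-2-oxopropyl}-5-methylbenzoate | COC(=O)c1cc(C)cc(OCc2ccccc2)c1CC(=O)Cc1c(OCc2ccccc2)cc(OC)c(Cl)c1OC
F0 | step 17 | none | none
F4 | step 10 | methyl 2,3-bis(benzyloxy)-5-methylbenzoate | COC(=O)c1cc(C)cc(OCc2ccccc2)c1OCc1ccccc1
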